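## Analysis of the target

Target 24 is a β-resorcylic acid. The benzene ring carries the carboxyl carbon C7 on C1, free hydroxyls on C2 and C4, and a saturated chain C1′–C13′ on C6. The chain holds two acetoxy stereocentres, C2′ and C12′, both S. Nine methylenes separate them, so neither can steer the other and each must be set on its own. C12′ is a methyl carbinol of the kind a chiral-pool epoxide supplies, while C2′ lies one carbon from the ring and is best set by reagent control on a C2′ carbonyl. The sensitive groups are the acid (a 2,4-dihydroxybenzoic acid loses CO2 with acid or heat), the two base-labile acetates, and the C2′ oxygen, which is δ to C7: a free C2′ hydroxyl beside the C7 ester or acid can close to a 3,4-dihydroisocoumarin. C2′ must therefore be acetylated before the carboxyl is unveiled, and the last step must be neutral and cold. The hard part is the contiguous array C6 (chain CH2), C1 (carboxyl), C2 (oxygen), together with placing two alkyl acetates beside two phenols and an acid that must end up free. The strategy rests on one feature: C7 and C1′ sit on the neighbouring ring carbons C1 and C6, next to the C2 oxygen. That is the pattern formed when a carbon–carbonyl bond adds across the C1≡C6 triple bond of a 3-oxygenated benzyne, the oxygen deciding which end receives which fragment.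

## Retrosynthetic reasoning

24 from 23. The three O–benzyl bonds (C7 ester, C2–O, C4–O) are cut last. Hydrogenolysis is neutral, needs no heat and leaves only a volatile hydrocarbon, so the acid and the acetates are never stressed. It also means the phenols stay masked while the acetates are put on, so no phenol/alcohol selectivity is needed.

23 from 22 from 21. The saturated chain is traced back to a 3′,9′-diyne and the two acetyl C–O bonds are cut, giving diol 21. The triple bonds are the footprints of the two C–C bond formations that assemble the chain. Acetylation is placed before saturation so that the free C2′ hydroxyl is capped immediately and cannot close onto C7.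

21 from 20. The C2′–H bond is cut, giving ynone 20. C2′ has no nearby stereocentre to lean on, so it must be set by a chiral catalyst. An alkynyl ketone is a very good substrate for enantioselective transfer hydrogenation, because the alkyne and the CH2Ar group differ sharply.

20 from 13 and 17. The C2′–C3′ bond is cut between the acyl carbon of Weinreb amide 13 and the terminal alkyne carbon of carbinol 17. C2′ is the carbonyl carbon that the key step leaves behind at the ester oxidation level. An acetylide is a weakly basic, unhindered nucleophile that stops cleanly at the ketone stage on a Weinreb amide. The hindered benzoate at C7 should be left alone.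

17 from 14 and 15. The C10′–C11′ bond is cut between the second alkyne end of diyne 14 and the CH2 of epoxide 15. Opening at the unsubstituted carbon does not touch the stereocentre, so C12′ is bought and not made.

13 from 12. The amide C–N bond is cut back to the arylacetic benzyl ester of 12. The two esters of 12 differ greatly in accessibility: the benzoate is flanked on both sides and deactivated by two donor oxygens. Aminolysis can therefore be confined to the CH2 ester without protecting-group steps.

12 from 8 and 9. This is the key disconnection: bonds C6–C1′ and C1–C7 are cut together. Both come from one C–C(=O) bond of malonate 9 added across aryne 10, which is generated from silyl triflate 8. Cutting here removes the whole substitution problem of the ring in one step and leaves achiral, easily made partners. The forward reaction must place the CH2 on C6 and the carbonyl on C1, which the benzyloxy group next to the triple bond of 10 should dictate.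

8 from 6, 2 and 1. The O–S bond of the triflate, the C–Si bond and the carbamate are cut in turn, back to phenol 1. The carbamate of 2 serves twice: it directs lithiation to the carbon between itself and a benzyloxy group, and it is then exchanged for the triflate under mild amine conditions that spare the C–Si bond.

## Alternatives that were turned down

Alternative 1: The ring bond C1–C6 is disconnected, so the arene is traced to an acyclic tetraketide masked as 6-[(6S,16S)-6,16-bis(tert-butyldimethylsilyloxy)-2,4-dioxoheptadecyl]-2,2-dimethyl-4H-1,3-dioxin-4-one A2. In the forward step A2 is heated with the alcohol that becomes the ester group. The ketal fragment leaves in a retro-[4+2] process, the acylketene is captured as a triketo ester, and mild base closes C1 onto the C6 carbonyl and dehydrates. The product of this key step is benzyl 2,4-dihydroxy-6-[(2S,12S)-2,12-bis(tert-butyldimethylsilyloxy)tridecyl]benzoate A1.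
- For: the ring regiochemistry is fixed by the chain, so no isomer question arises. The phenols appear free, and both stereocentres enter by building block.
- Against: in A2 the C2′ silyloxy group is β to the C6 ketone, so the base needed for aldol closure can eliminate it (E1cB) and destroy the stereocentre. Compound A1 carries silyl ethers where acetates are wanted, beside free phenols. Desilylation of A1 frees the C2′ hydroxyl next to the ester (lactonisation), and the two alcohols must then be acetylated in the presence of two more reactive phenols. Compound A2 itself needs the whole chain as an activated acid and two C-acylations.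
- Comparison: this route is stronger on ring regiocontrol, which is intrinsic there and only substituent-directed in the chosen route. The chosen route keeps phenols and acid benzylated until one neutral final step, so acetylation needs no selectivity, and it is shorter.

Alternative 2: The C2′–O and C12′–O bonds are disconnected, leading to the bis(methyl ketone) benzyl 2,4-bis(benzyloxy)-6-[(2S,12S)-2-acetyl-12-methyl-13-oxotetradecyl]benzoate A4. A buffered peracid effects a double Baeyer–Villiger oxidation of A4, the secondary carbon migrating in preference to methyl with retention. The product of this key step is benzyl 2,4-bis(benzyloxy)-6-[(2S,12S)-2,12-diacetoxytridecyl]benzoate A3. Compound A3 is identical with 23 of the chosen route.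
- For: both acetates arrive in one step, and a free C2′ hydroxyl never exists beside C7 on the way to A3, so the lactonisation hazard is absent. On that point it is stronger than the chosen route.
- Against: the stereochemical problem moves from C–O to C–C. Compound A4 has two α-acyl methine stereocentres, each needing its own auxiliary-controlled alkylation and each open to epimerisation by enolisation until the oxidation. Methyl migration and peracid attack on the electron-rich bis(benzyloxy)arene are further leaks. The ring–chain bond is still unsolved.
- Comparison: the chosen route sets both centres as configurationally stable carbinols, one bought and one from a catalytic reduction. It answers the lactonisation risk by acetylating 21 at once, and it arrives at 23, the same structure as A3, in fewer steps.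

Alternative 3: The ring bonds C1–C2 and C5–C6 are disconnected. The arene is built from the ynoate benzyl (5S,15S)-5,15-diacetoxyhexadec-2-ynoate A6, which supplies C7, C1, C6 and the chain, and the diene 5,5-dimethyl-1,3-bis(trimethylsilyloxy)cyclohexa-1,3-diene A7, which supplies C2–C5 with both oxygens. A thermal [4+2] addition of A6 to A7 is followed by a retro-[4+2] loss of the gem-dimethyl two-carbon bridge as a volatile alkene. After desilylating work-up the product of this key step is benzyl 2,4-dihydroxy-6-[(2S,12S)-2,12-diacetoxytridecyl]benzoate A5.
- For: it is the most convergent plan. The chain arrives complete with both acetates, the polarities match (the unsubstituted diene terminus C5 bonds to the β-carbon C6), and from A5 only one hydrogenolysis remains. In convergence and in steps after the key step it is stronger than the chosen route.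
- Against: a β-alkyl ynoate with a single activating group is a sluggish dienophile, so high temperatures are needed. Under those conditions the bis(silyl enol ether) A7 is fragile, and A6 can isomerise at its acidic C1′ methylene or lose the C2′ acetate by β-elimination. Compound A6 needs a long preparation, and all the chiral material is staked on the riskiest step.
- Comparison: the chosen route runs its risky C–C bond formation early, at moderate temperature, on cheap achiral partners. The stereocentres are added afterwards by dependable carbonyl chemistry, so a failure costs little, whereas a failure on the way to A5 costs the whole chiral chain.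

Key step: step 4

Remark on the chemistry: the sense of the transfer hydrogenation in step 8 is assumed to follow the usual behaviour of alkynyl ketones with this catalyst family, the alkyne taking the place an aryl group has in aryl ketones. The C2′ descriptor is R in 21 and 22 and S in 23 and 24 only because saturating C3′≡C4′ drops C3′ below C1′ in rank; no bond at C2′ changes.

## Route

Step 1
Reactants: 1 3,5-bis(benzyloxy)phenol
Product: 2 3,5-bis(benzyloxy)phenyl N-isopropylcarbamate
Conditions: i-PrNCO, Et3N (cat.), CH2Cl2, rt
Reagents that add atoms: isopropyl isocyanate, CC(C)N=C=O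
Why: Base-catalysed addition of the phenol to the isocyanate (carbamoylation) should give the secondary carbamate, which directs the next step and can later be removed under mild amine conditions.

Step 2
Reactants: 2 3,5-bis(benzyloxy)phenyl N-isopropylcarbamate
Product: 6 3,5-bis(benzyloxy)-2-(trimethylsilyl)phenyl N-isopropylcarbamate, via N-silyl carbamate 3 (not isolated), via aryllithium 4 (not isolated), via doubly silylated carbamate 5 (not isolated)
Conditions: TBSOTf, TMEDA, Et2O, 0 °C → rt; n-BuLi, TMEDA, −78 °C; TMSCl, −78 °C → rt; aq. NaHSO4
Reagents that add atoms: chlorotrimethylsilane, C[Si](C)(C)Cl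
Why: Directed ortho-metalation: N-silylation in the flask masks the N–H, the carbamate and the flanking benzyloxy group together direct lithiation to C2 (the two ortho positions are equivalent by symmetry), and TMSCl traps the aryllithium. The N-silyl group falls off on acidic work-up, and −78 °C should hold back benzylic deprotonation of the ethers and anionic Fries migration.

Step 3
Reactants: 6 3,5-bis(benzyloxy)-2-(trimethylsilyl)phenyl N-isopropylcarbamate
Product: 8 3,5-bis(benzyloxy)-2-(trimethylsilyl)phenyl trifluoromethanesulfonate, via 3,5-bis(benzyloxy)-2-(trimethylsilyl)phenol 7 (not isolated)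
Conditions: DBU, Et2NH, MeCN, 40 °C; then PhNTf2, rt
Reagents that add atoms: N-phenylbis(trifluoromethanesulfonimide), O=S(=O)(N(c1ccccc1)S(=O)(=O)C(F)(F)F)C(F)(F)F
Why: DBU should trigger E1cB loss of the isocyanate from the secondary carbamate (scavenged by Et2NH), and the phenoxide is triflated in the same flask. The C–Si bond meets neither acid nor fluoride.

Step 4
Reactants: 8 3,5-bis(benzyloxy)-2-(trimethylsilyl)phenyl trifluoromethanesulfonate; 9 dibenzyl malonate
Product: 12 benzyl 2,4-bis(benzyloxy)-6-(2-benzyloxy-2-oxoethyl)benzoate, via 3,5-bis(benzyloxy)benzyne 10 (not isolated), via caesium benzocyclobutenoxide 11 (not isolated)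
Conditions: CsF (3 equiv), 9 (1.5 equiv), MeCN, 80 °C
Reagents that add atoms: none
Why: Fluoride attacks silicon in 8 and triflate leaves, releasing aryne 10, whose triple bond joins the future C1 and C6 with a benzyloxy group on the neighbouring C2. The caesium enolate of 9 should add to the aryne carbon remote from that oxygen (future C6): the inductively withdrawing oxygen distorts the aryne so that this carbon is the more electrophilic, and the charge developing at C1 lies beside the oxygen where it is best stabilised; this is the one selectivity the step needs, and the substrate supplies it. The aryl anion at C1 then attacks an ester carbonyl of the malonate unit in a 4-exo-trig closure to the benzocyclobutenoxide 11, a four-membered ring that does not last. Strain relief drives its fragmentation to the ester-stabilised enolate, which excess 9 protonates, so the net result is insertion of C1≡C6 into a C–C(=O) bond: C6–C1′ and C1–C7 form in one operation, C7 as the benzoate and C2′ as the second ester. The closest known reaction type is the fluoride-induced acyl-alkylation of arynes by β-keto esters and malonates. No stereocentre is created. Because every ester in both partners is a benzyl ester, any alkoxide exchange is degenerate, and the product carries only groups that hydrogenolysis removes at the end.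

Step 5
Reactants: 12 benzyl 2,4-bis(benzyloxy)-6-(2-benzyloxy-2-oxoethyl)benzoate
Product: 13 benzyl 2,4-bis(benzyloxy)-6-{2-[methoxy(methyl)amino]-2-oxoethyl}benzoate
Conditions: MeNHOMe·HCl, AlMe3, CH2Cl2, 0 °C → rt; 1 M HCl work-up
Reagents that add atoms: N,O-dimethylhydroxylamine hydrochloride, CNOC.Cl
Why: Weinreb aminolysis by the aluminium amide formed from AlMe3. The arylacetic ester should react, while the benzoate, flanked on both sides and deactivated by two donor oxygens, should be left alone.

Step 6
Reactants: 14 1,7-octadiyne; 15 (S)-propylene oxide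
Product: 17 (S)-undeca-4,10-diyn-2-ol, via octa-1,7-diyn-1-yllithium 16 (not isolated)
Conditions: 14 (3 equiv), n-BuLi (1 equiv), THF, −78 °C; BF3·OEt2; 15, −78 °C; aq. NH4Cl
Reagents that add atoms: none
Why: BF3-assisted SN2 opening of the epoxide by the lithium acetylide at the unsubstituted carbon, so the stereocentre of 15 is carried over untouched as the S carbinol (future C12′). The excess of diyne suppresses double alkylation and is distilled off.

Step 7
Reactants: 13 benzyl 2,4-bis(benzyloxy)-6-{2-[methoxy(methyl)amino]-2-oxoethyl}benzoate; 17 (S)-undeca-4,10-diyn-2-ol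
Product: 20 benzyl 2,4-bis(benzyloxy)-6-[(12S)-12-hydroxy-2-oxotrideca-3,9-diyn-1-yl]benzoate, via dilithio alkynol 18 (not isolated), via lithium hemiaminal adduct 19 (not isolated)
Conditions: 17 (1.5 equiv), n-BuLi (3.0 equiv), THF, −78 → 0 °C; 13, −78 → −30 °C; aq. NH4Cl at −78 °C
Reagents that add atoms: none
Why: Weinreb ketone synthesis: the acetylide end of the dianion adds to the amide while the alkoxide end is inert. The chelated tetrahedral adduct should hold until the cold quench, so no over-addition occurs and the ynone never meets base; the hindered benzoate is not expected to react.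

Step 8
Reactants: 20 benzyl 2,4-bis(benzyloxy)-6-[(12S)-12-hydroxy-2-oxotrideca-3,9-diyn-1-yl]benzoate
Product: 21 benzyl 2,4-bis(benzyloxy)-6-[(2R,12S)-2,12-dihydroxytrideca-3,9-diyn-1-yl]benzoate
Conditions: Ru(p-cymene)[(R,R)-TsDPEN] amido complex (2 mol %; from RuCl(p-cymene)[(R,R)-TsDPEN] and KOH, washed free of base), i-PrOH, rt
Reagents that add atoms: none
Why: Noyori-type asymmetric transfer hydrogenation: hydride on ruthenium and proton on nitrogen are delivered through a six-membered transition state in which the alkyne lies on the side of the arene ligand, so the (R,R) ligand should give the R carbinol at C2′ (the later 2′S centre). The conditions are base-free, and alkynes, benzyl groups and the ester are untouched.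

Step 9
Reactants: 21 benzyl 2,4-bis(benzyloxy)-6-[(2R,12S)-2,12-dihydroxytrideca-3,9-diyn-1-yl]benzoate
Product: 22 benzyl 2,4-bis(benzyloxy)-6-[(2R,12S)-2,12-diacetoxytrideca-3,9-diyn-1-yl]benzoate
Conditions: Ac2O, pyridine, DMAP (cat.), CH2Cl2, 0 °C → rt
Reagents that add atoms: acetic anhydride, CC(=O)OC(C)=O
Why: DMAP-catalysed acylation of both secondary hydroxyls with retention. Capping the C2′ hydroxyl at once removes the nucleophile that could close onto C7, and the phenols are still benzylated, so no selectivity is needed.

Step 10
Reactants: 22 benzyl 2,4-bis(benzyloxy)-6-[(2R,12S)-2,12-diacetoxytrideca-3,9-diyn-1-yl]benzoate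
Product: 23 benzyl 2,4-bis(benzyloxy)-6-[(2S,12S)-2,12-diacetoxytridecyl]benzoate
Conditions: H2 (1 atm), PtO2, EtOAc, rt
Reagents that add atoms: none
Why: Heterogeneous hydrogenation of both triple bonds. Platinum has little tendency to allylic C–O hydrogenolysis or double-bond migration, so the C2′ acetate and its configuration should be kept; any partial loss of benzyl groups is harmless because the next step removes them all.

Step 11
Reactants: 23 benzyl 2,4-bis(benzyloxy)-6-[(2S,12S)-2,12-diacetoxytridecyl]benzoate
Product: 24 6-[(2S,12S)-2,12-diacetoxytridecyl]-2,4-dihydroxybenzoic acid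
Conditions: H2 (1 atm), Pd/C, EtOAc, rt
Reagents that add atoms: none
Why: Hydrogenolysis of the benzyl ester and both benzyl ethers at neutral pH and room temperature, so the decarboxylation-prone acid and the acetates meet neither acid, base nor heat.

## Compound list

1 | 3,5-bis(benzyloxy)phenol | Oc1cc(OCc2ccccc2)cc(OCc2ccccc2)c1 | starting material
2 | 3,5-bis(benzyloxy)phenyl N-isopropylcarbamate | CC(C)NC(=O)Oc1cc(OCc2ccccc2)cc(OCc2ccccc2)c1 | intermediate
3 | 3,5-bis(benzyloxy)phenyl N-(tert-butyldimethylsilyl)-N-isopropylcarbamate (formed in the flask) | CC(C)N(C(=O)Oc1cc(OCc2ccccc2)cc(OCc2ccccc2)c1)[Si](C)(C)C(C)(C)C | intermediate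
4 | 2-lithio derivative of 3, lithium on the carbon between the carbamate oxygen and a benzyloxy group (formed in the flask) | [Li]c1c(OC(=O)N(C(C)C)[Si](C)(C)C(C)(C)C)cc(OCc2ccccc2)cc1OCc1ccccc1 | intermediate
5 | 3,5-bis(benzyloxy)-2-(trimethylsilyl)phenyl N-(tert-butyldimethylsilyl)-N-isopropylcarbamate (formed in the flask) | C[Si](C)(C)c1c(OC(=O)N(C(C)C)[Si](C)(C)C(C)(C)C)cc(OCc2ccccc2)cc1OCc1ccccc1 | intermediate
6 | 3,5-bis(benzyloxy)-2-(trimethylsilyl)phenyl N-isopropylcarbamate | C[Si](C)(C)c1c(OC(=O)NC(C)C)cc(OCc2ccccc2)cc1OCc1ccccc1 | intermediate
7 | 3,5-bis(benzyloxy)-2-(trimethylsilyl)phenol (formed in the flask, as its DBU salt) | C[Si](C)(C)c1c(O)cc(OCc2ccccc2)cc1OCc1ccccc1 | intermediate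
8 | 3,5-bis(benzyloxy)-2-(trimethylsilyl)phenyl trifluoromethanesulfonate | C[Si](C)(C)c1c(OS(=O)(=O)C(F)(F)F)cc(OCc2ccccc2)cc1OCc1ccccc1 | intermediate
9 | dibenzyl malonate | O=C(CC(=O)OCc1ccccc1)OCc1ccccc1 | starting material
10 | 3,5-bis(benzyloxy)benzyne (formed in the flask) | C1(OCc2ccccc2)=CC(OCc2ccccc2)=CC#C1 | intermediate
11 | caesium salt of benzyl 2,4,8-tris(benzyloxy)-8-oxidobicyclo[4.2.0]octa-1,3,5-triene-7-carboxylate (formed in the flask) | [Cs+].[O-]C1(OCc2ccccc2)C(C(=O)OCc2ccccc2)c2cc(OCc3ccccc3)cc(OCc3ccccc3)c12 | intermediate
12 | benzyl 2,4-bis(benzyloxy)-6-(2-benzyloxy-2-oxoethyl)benzoate | O=C(Cc1cc(OCc2ccccc2)cc(OCc2ccccc2)c1C(=O)OCc1ccccc1)OCc1ccccc1 | intermediate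
13 | benzyl 2,4-bis(benzyloxy)-6-{2-[methoxy(methyl)amino]-2-oxoethyl}benzoate | CON(C)C(=O)Cc1cc(OCc2ccccc2)cc(OCc2ccccc2)c1C(=O)OCc1ccccc1 | intermediate
14 | 1,7-octadiyne | C#CCCCCC#C | starting material
15 | (S)-propylene oxide | C[C@H]1CO1 | starting material
16 | octa-1,7-diyn-1-yllithium (formed in the flask) | [Li]C#CCCCCC#C | intermediate
17 | (S)-undeca-4,10-diyn-2-ol | C[C@H](O)CC#CCCCCC#C | intermediate
18 | dilithium derivative of 17, lithium alkoxide and lithium acetylide (formed in the flask) | C[C@H](O[Li])CC#CCCCCC#C[Li] | intermediate
19 | dilithium salt of the tetrahedral adduct, benzyl 2,4-bis(benzyloxy)-6-[(12S)-2,12-bis(lithiooxy)-2-[methoxy(methyl)amino]trideca-3,9-diyn-1-yl]benzoate (formed in the flask) | C[C@H](O[Li])CC#CCCCCC#CC(O[Li])(N(C)OC)Cc1cc(OCc2ccccc2)cc(OCc2ccccc2)c1C(=O)OCc1ccccc1 | intermediate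
20 | benzyl 2,4-bis(benzyloxy)-6-[(12S)-12-hydroxy-2-oxotrideca-3,9-diyn-1-yl]benzoate | C[C@H](O)CC#CCCCCC#CC(=O)Cc1cc(OCc2ccccc2)cc(OCc2ccccc2)c1C(=O)OCc1ccccc1 | intermediate
21 | benzyl 2,4-bis(benzyloxy)-6-[(2R,12S)-2,12-dihydroxytrideca-3,9-diyn-1-yl]benzoate | C[C@H](O)CC#CCCCCC#C[C@H](O)Cc1cc(OCc2ccccc2)cc(OCc2ccccc2)c1C(=O)OCc1ccccc1 | intermediate
22 | benzyl 2,4-bis(benzyloxy)-6-[(2R,12S)-2,12-diacetoxytrideca-3,9-diyn-1-yl]benzoate | C[C@H](OC(C)=O)CC#CCCCCC#C[C@H](OC(C)=O)Cc1cc(OCc2ccccc2)cc(OCc2ccccc2)c1C(=O)OCc1ccccc1 | intermediate
23 | benzyl 2,4-bis(benzyloxy)-6-[(2S,12S)-2,12-diacetoxytridecyl]benzoate | C[C@H](OC(C)=O)CCCCCCCCC[C@H](OC(C)=O)Cc1cc(OCc2ccccc2)cc(OCc2ccccc2)c1C(=O)OCc1ccccc1 | intermediate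
24 | 6-[(2S,12S)-2,12-diacetoxytridecyl]-2,4-dihydroxybenzoic acid | CC(=O)O[C@@H](CCCCCCCCC[C@H](C)OC(C)=O)Cc1cc(O)cc(O)c1C(=O)O | target

## Step count and least certain steps

Total: 11 steps. Longest linear sequence: 10 steps (steps 1–5 and 7–11, from 1 to 24); step 6 is a one-step side branch.

Step 4 (key step). The aryl anion formed after enolate addition may be protonated by the acidic methylene of 9 before it closes onto the rather weakly electrophilic ester carbonyl. That would give plain C-arylation with no carboxyl transfer, and the product could be arylated again. Some loss of regiocontrol in the enolate addition is a lesser risk. The fallback makes the same two bonds one after the other without an aryne; it sets out from carbamate 2 and returns at diester 12. Aryllithium 4, generated as in step 2, is quenched with benzyl chloroformate in place of TMSCl to give benzyl 2,4-bis(benzyloxy)-6-{[(tert-butyldimethylsilyl)(isopropyl)carbamoyl]oxy}benzoate F1. Acidic work-up removes the N-silyl group and leaves benzyl 2,4-bis(benzyloxy)-6-[(isopropylcarbamoyl)oxy]benzoate F2. DBU and Et2NH free benzyl 2,4-bis(benzyloxy)-6-hydroxybenzoate F3, and PhNTf2 converts it into benzyl 2,4-bis(benzyloxy)-6-{[(trifluoromethyl)sulfonyl]oxy}benzoate F4. A palladium-catalysed enolate arylation of malonate 9 with F4 [Pd(OAc)2, P(t-Bu)3, K3PO4, toluene] gives dibenzyl 2-[3,5-bis(benzyloxy)-2-(benzyloxycarbonyl)phenyl]malonate F5. One equivalent of KOH cleaves one of the unhindered malonate esters to 2-[3,5-bis(benzyloxy)-2-(benzyloxycarbonyl)phenyl]-3-(benzyloxy)-3-oxopropanoic acid F6, which loses CO2 on gentle warming after acidification and so arrives at 12.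

Step 7. The CH2 of 13 is activated by the amide and by an aryl ring bearing an ortho ester, so proton transfer to the acetylide or alkoxide may compete with addition and return starting material. The fallback replaces the amide by a faster electrophile; it sets out from Weinreb amide 13 and returns at ynone 20. Reduction with i-Bu2AlH (THF, −78 °C) gives benzyl 2,4-bis(benzyloxy)-6-(2-oxoethyl)benzoate F7. Dianion 18 adds to this aldehyde at −78 °C faster than it deprotonates it, and protonation in the cold (before the alkoxide can close onto C7) gives benzyl 2,4-bis(benzyloxy)-6-[(2RS,12S)-2,12-dihydroxytrideca-3,9-diyn-1-yl]benzoate F8 as a mixture at C2′. MnO2 in CH2Cl2 oxidises only the propargylic hydroxyl and delivers 20.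

Step 8. The C1′ methylene of 20 lies between an aryl ring and an ynone. The basic amido catalyst may therefore cause enolisation and isomerisation of the ynone, or the enolate may bind and stall the catalyst. Reversible dehydrogenation at the free C12′ carbinol could also erode that centre. The fallback sets out from 20 and returns at 21 with a stoichiometric, non-basic reagent: Midland reduction with (R)-Alpine-Borane (the B-isopinocampheyl-9-borabicyclo[3.3.1]nonane from (+)-α-pinene) in THF at room temperature. It transfers hydride through a cyclic transition state in which the slim alkyne takes the small-group position. It should give the same R carbinol, and it cannot oxidise C12′.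

Step 10. At the half-reduced stage the C2′ acetate is allylic. Hydrogenolysis of the C2′–O bond or migration of the double bond toward C2′ (loss of configuration by way of an enol acetate) may occur. The fallback changes the order so that the allylic leaving group is a hydroxyl; it sets out from diol 21 and returns at 23. Hydrogenation of 21 over PtO2 in EtOAc gives benzyl 2,4-bis(benzyloxy)-6-[(2S,12S)-2,12-dihydroxytridecyl]benzoate F9, which is acetylated without delay (Ac2O, pyridine, DMAP) to 23.

## Further compounds

F1 | step 4 | benzyl 2,4-bis(benzyloxy)-6-{[(tert-butyldimethylsilyl)(isopropyl)carbamoyl]oxy}benzoate | CC(C)N(C(=O)Oc1cc(OCc2ccccc2)cc(OCc2ccccc2)c1C(=O)OCc1ccccc1)[Si](C)(C)C(C)(C)C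
F2 | step 4 | benzyl 2,4-bis(benzyloxy)-6-[(isopropylcarbamoyl)oxy]benzoate | CC(C)NC(=O)Oc1cc(OCc2ccccc2)cc(OCc2ccccc2)c1C(=O)OCc1ccccc1
F3 | step 4 | benzyl 2,4-bis(benzyloxy)-6-hydroxybenzoate | Oc1cc(OCc2ccccc2)cc(OCc2ccccc2)c1C(=O)OCc1ccccc1
F4 | step 4 | benzyl 2,4-bis(benzyloxy)-6-{[(trifluoromethyl)sulfonyl]oxy}benzoate | O=C(OCc1ccccc1)c1c(OS(=O)(=O)C(F)(F)F)cc(OCc2ccccc2)cc1OCc1ccccc1
F5 | step 4 | dibenzyl 2-[3,5-bis(benzyloxy)-2-(benzyloxycarbonyl)phenyl]malonate | O=C(OCc1ccccc1)C(C(=O)OCc1ccccc1)c1cc(OCc2ccccc2)cc(OCc2ccccc2)c1C(=O)OCc1ccccc1
F6 | step 4 | 2-[3,5-bis(benzyloxy)-2-(benzyloxycarbonyl)phenyl]-3-(benzyloxy)-3-oxopropanoic acid | O=C(O)C(C(=O)OCc1ccccc1)c1cc(OCc2ccccc2)cc(OCc2ccccc2)c1C(=O)OCc1ccccc1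
F7 | step 7 | benzyl 2,4-bis(benzyloxy)-6-(2-oxoethyl)benzoate | O=CCc1cc(OCc2ccccc2)cc(OCc2ccccc2)c1C(=O)OCc1ccccc1
F8 | step 7 | benzyl 2,4-bis(benzyloxy)-6-[(2RS,12S)-2,12-dihydroxytrideca-3,9-diyn-1-yl]benzoate | C[C@H](O)CC#CCCCCC#CC(O)Cc1cc(OCc2ccccc2)cc(OCc2ccccc2)c1C(=O)OCc1ccccc1
F0 | step 8 | none | none
F9 | step 10 | benzyl 2,4-bis(benzyloxy)-6-[(2S,12S)-2,12-dihydroxytridecyl]benzoate | C[C@H](O)CCCCCCCCC[C@H](O)Cc1cc(OCc2ccccc2)cc(OCc2ccccc2)c1C(=O)OCc1ccccc1
A1 | alternative 1 | benzyl 2,4-dihydroxy-6-[(2S,12S)-2,12-bis(tert-butyldimethylsilyloxy)tridecyl]benzoate | CC(C)(C)[Si](C)(C)O[C@@H](CCCCCCCCC[C@H](C)O[Si](C)(C)C(C)(C)C)Cc1cc(O)cc(O)c1C(=O)OCc1ccccc1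
A2 | alternative 1 | 6-[(6S,16S)-6,16-bis(tert-butyldimethylsilyloxy)-2,4-dioxoheptadecyl]-2,2-dimethyl-4H-1,3-dioxin-4-one | CC(C)(C)[Si](C)(C)O[C@@H](CCCCCCCCC[C@H](C)O[Si](C)(C)C(C)(C)C)CC(=O)CC(=O)CC1=CC(=O)OC(C)(C)O1
A3 | alternative 2 | benzyl 2,4-bis(benzyloxy)-6-[(2S,12S)-2,12-diacetoxytridecyl]benzoate | CC(=O)O[C@@H](CCCCCCCCC[C@H](C)OC(C)=O)Cc1cc(OCc2ccccc2)cc(OCc2ccccc2)c1C(=O)OCc1ccccc1
A4 | alternative 2 | benzyl 2,4-bis(benzyloxy)-6-[(2S,12S)-2-acetyl-12-methyl-13-oxotetradecyl]benzoate | CC(=O)[C@@H](CCCCCCCCC[C@H](C)C(C)=O)Cc1cc(OCc2ccccc2)cc(OCc2ccccc2)c1C(=O)OCc1ccccc1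
A5 | alternative 3 | benzyl 2,4-dihydroxy-6-[(2S,12S)-2,12-diacetoxytridecyl]benzoate | CC(=O)O[C@@H](CCCCCCCCC[C@H](C)OC(C)=O)Cc1cc(O)cc(O)c1C(=O)OCc1ccccc1
A6 | alternative 3 | benzyl (5S,15S)-5,15-diacetoxyhexadec-2-ynoate | CC(=O)O[C@@H](CCCCCCCCC[C@H](C)OC(C)=O)CC#CC(=O)OCc1ccccc1
A7 | alternative 3 | 5,5-dimethyl-1,3-bis(trimethylsilyloxy)cyclohexa-1,3-diene | CC1(C)CC(O[Si](C)(C)C)=CC(O[Si](C)(C)C)=C1
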